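**Retrosynthetic overview**
1. Last step, both bicycles closed together: an aromatic 24-membered bis(3-alkylpyridinium) macrocycle gives the target by one-flask dearomatising reduction, double-bond shift to two cyclic enamines and acid-triggered transannular closure (N,O-acetal on the hydroxyl side, Mannich on the ketone side). Six of the eight stereocentres settle here under thermodynamic control from the C15/C32 pair.
2. Macrocycle ⇐ linear pyridinium enone by intramolecular aza-Michael N-alkylation (N4–C3); the ketone is then masked as a dimethyl ketal.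
3. Linear precursor ⇐ N30–C31 iodide-assisted Menshutkin union of two 3-picoline-derived pieces: an achiral pyridine enone and a pyridine hydroxy tosylate.
4. Hydroxy tosylate ⇐ the same enone (asymmetric C=O hydrogenation sets C15, anti-hydroboration sets C32, tosylation); enone ⇐ 3-picoline by lateral lithiation/alkylation and Weinreb acylation.
5. Ring order: two pyridine rings (bought) → 24-membered ring → both piperidine rings unveiled, then the 1,3-oxazine ring (ring B side) and the ketone ring (ring A side) in the same flask.

Locants (C2, N4, C8, C15, O16, C17, C18, C24, C25, C26, N30, C31, C32) count the atoms of the target SMILES from left to right, with the carbonyl oxygen on C25 left out of the count. Ring A is the nitrogen ring that ends in the quinolizidinone, ring B the one that ends in the oxaquinolizidine.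
Assumption: N-methoxy-N-methylmethacrylamide and RuCl2[(S)-xylbinap][(S)-daipen] are taken as catalogue items.

**Route**

Step 1
Reactants: 1 3-methylpyridine (3-picoline); 2 1-bromo-5-chloropentane
Product: 4 3-(6-chlorohexyl)pyridine, via pyridin-3-ylmethyllithium 3 (not isolated)
Conditions: LiN(iPr)2 (1.1 equiv), THF, −78 °C, 45 min; then 2 (1.2 equiv), −78 → 0 °C
Reagents that add atoms: none
Why: Lateral (benzylic-type) lithiation of 3-picoline followed by SN2 alkylation at the more reactive C–Br end of the dihalide gives the C6 chain with a chloride that is too slow to quaternise the pyridine on handling.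

Step 2
Reactants: 4 3-(6-chlorohexyl)pyridine; 5 N-methoxy-N-methylmethacrylamide
Product: 7 2-methyl-9-(pyridin-3-yl)non-1-en-3-one, via 6-(pyridin-3-yl)hexylmagnesium chloride 6 (not isolated)
Conditions: Mg, LiCl, THF, 50 °C; then 5 (1.2 equiv), −30 → 0 °C; cold 1 M HCl, then NaHCO3
Reagents that add atoms: none
Why: Grignard formation from the primary chloride (an unactivated pyridine ring is inert to it) and Weinreb ketone synthesis, in which the N-methoxy-N-methylamide stops at mono-addition, release the isopropenyl ketone only on acidic work-up.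

Step 3
Reactants: 7 2-methyl-9-(pyridin-3-yl)non-1-en-3-one
Product: 8 (R)-2-methyl-9-(pyridin-3-yl)non-1-en-3-ol
Conditions: H2 (8 atm), RuCl2[(S)-xylbinap][(S)-daipen] (0.2 mol%), K2CO3 (5 mol%), iPrOH, 25 °C
Reagents that add atoms: none
Why: Noyori asymmetric hydrogenation with a Ru diphosphine/diamine catalyst is carbonyl-selective beside the alkene and tolerates pyridine; the alkenyl group plays the part of the aryl group of aryl alkyl ketones, so the (S,S) catalyst sets C15 as R.

Step 4
Reactants: 8 (R)-2-methyl-9-(pyridin-3-yl)non-1-en-3-ol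
Product: 10 (2S,3R)-2-methyl-9-(pyridin-3-yl)nonane-1,3-diol, via bis(9-BBN) organoborane 9 (not isolated)
Conditions: 9-BBN (3.5 equiv), THF, 0 → 25 °C; then 3 M NaOH, 30% H2O2, 0 → 25 °C
Reagents that add atoms: hydrogen peroxide, OO
Why: Substrate-controlled hydroboration–oxidation of a 1,1-disubstituted alkene next to a carbinol: in the A(1,3)-strain-minimised conformer (carbinol C–H eclipsing the alkene) the bulky 9-BBN adds anti to the alkyl chain, which sets C32 as S in the 2,3-anti diol (about 10:1 expected, minor isomer removed by chromatography), the excess borane covering the pyridine nitrogen and the hydroxyl.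

Step 5
Reactants: 10 (2S,3R)-2-methyl-9-(pyridin-3-yl)nonane-1,3-diol
Product: 11 (2S,3R)-3-hydroxy-2-methyl-9-(pyridin-3-yl)nonyl 4-methylbenzenesulfonate
Conditions: TsCl (1.05 equiv), Et3N, DMAP (5 mol%), CH2Cl2, −20 → 0 °C; kept cold and used at once
Reagents that add atoms: 4-methylbenzenesulfonyl chloride (TsCl), Cc1ccc(cc1)S(Cl)(=O)=O
Why: DMAP-catalysed sulfonylation picks the primary hydroxyl over the hindered secondary one and touches no stereocentre.

Step 6
Reactants: 11 (2S,3R)-3-hydroxy-2-methyl-9-(pyridin-3-yl)nonyl 4-methylbenzenesulfonate; 7 2-methyl-9-(pyridin-3-yl)non-1-en-3-one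
Product: 13 1-[(2S,3R)-3-hydroxy-2-methyl-9-(pyridin-3-yl)nonyl]-3-(8-methyl-7-oxonon-8-en-1-yl)pyridin-1-ium iodide, via hydroxy iodide 12 (not isolated)
Conditions: 7 (4 equiv, 1 M), NaI (1.3 equiv), BHT (1 mol%), MeCN, 75 °C, dark; 11 in MeCN added over 12 h, then 6 h more; evaporate, take up in CH2Cl2, filter off sodium 4-methylbenzenesulfonate (NaOTs); Et2O trituration (excess 7 recovered)
Reagents that add atoms: sodium iodide, [Na+].[I-]
Why: Finkelstein exchange (SN2, driven by NaOTs precipitating from MeCN) turns the sluggish beta-branched primary tosylate into the iodide 12, which quaternises the pyridine of 7 in a Menshutkin reaction (SN2) to form N30–C31; slow addition into excess 7 keeps self-alkylation low, neither pyridine nor iodide adds to the enone without a proton source, and no stereocentre is involved.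

Step 7
Reactants: 13 linear pyridinium enone iodide
Product: 15 ketal-protected 24-membered bis(pyridinium) macrocycle diiodide, via keto bis(pyridinium) macrocycle 14 (not isolated)
Conditions: HI (57% aq., 1.05 equiv), MeCN (2 mM), Ar, dark, 60 °C, 48 h; concentrate; then HC(OMe)3 (10 equiv), MeOH, 40 °C; precipitate from Et2O
Reagents that add atoms: hydrogen iodide, I; trimethyl orthoformate, COC(OC)OC
Why: Acid-mediated aza-Michael (conjugate) addition of the ring A pyridine, present as its hydroiodide, to the isopropenyl ketone forms N4–C3 as a 1-(2-methyl-3-oxoalkyl)pyridinium salt (any beta-iodo ketone formed from HI alkylates the same nitrogen); the addition is reversible, so at 2 mM open oligomers funnel to the 24-membered ring, the ketone is then masked by acid-catalysed ketalisation for the hydride and base stages to come, and C2 forms as a mixture that is equilibrated in step 8.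

Step 8
Reactants: 15 ketal-protected 24-membered bis(pyridinium) macrocycle diiodide
Product: 19 CNP0236330.1 (target), via bis(tetrahydropyridine) ketal 16 (not isolated), via bis(enamine) ketal 17 (not isolated), via keto bis(iminium) salt 18 (not isolated)
Conditions: NaBH4 (8 equiv), MeOH, −20 → 40 °C; aq. Na2CO3/CH2Cl2 extraction (removes NaI), evaporate, crude extract taken on; KOtBu (6 equiv), DMSO, 60 °C, Ar; then aq. TFA (pH 1), 45 °C; NaOAc buffer (pH 5), 60 °C; aq. K2CO3
Reagents that add atoms: water, O
Why: Proposed new method: borohydride dearomatises both pyridinium rings to 3-alkyl-1,2,5,6-tetrahydropyridines (hydride at C2 of each ring, C-protonation, hydride at C6), tert-butoxide in DMSO shifts each double bond through the allylic alpha-amino carbanion into the conjugated C17=C18 and C26=C8 enamines, and acid C-protonates these to 2,3,4,5-tetrahydropyridinium ions that are captured in six-membered closures by the C15 hydroxyl (N,O-acetal at C17) and, after ketal hydrolysis, by the ketone enol at C24 (intramolecular Mannich reaction at C26); C2, C8, C17, C18, C24 and C26 all stay epimerisable in the buffer (enolisation, iminium–enamine exchange, retro-Mannich, N,O-acetal opening) and settle relative to the fixed C15/C32 pair into the trans-fused all-equatorial oxaquinolizidine and the trans-quinolizidinone with equatorial methyl, equatorial C8 chain and axial C24 chain (which avoids the peri clash); the closest known reaction types are NaBH4 reduction of pyridinium salts, KOtBu/DMSO allylamine-to-enamine isomerisation with acid cyclisation of the 2-piperideine, iminium N,O-acetalisation and the intramolecular Mannich reaction.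

**Compound list**
1 | 3-methylpyridine (3-picoline) | Cc1cccnc1 | starting material
2 | 1-bromo-5-chloropentane | ClCCCCCBr | starting material
3 | pyridin-3-ylmethyllithium (not isolated) | [Li]Cc1cccnc1 | intermediate
4 | 3-(6-chlorohexyl)pyridine | ClCCCCCCc1cccnc1 | intermediate
5 | N-methoxy-N-methylmethacrylamide | C=C(C)C(=O)N(C)OC | starting material
6 | 6-(pyridin-3-yl)hexylmagnesium chloride (not isolated) | Cl[Mg]CCCCCCc1cccnc1 | intermediate
7 | 2-methyl-9-(pyridin-3-yl)non-1-en-3-one | C=C(C)C(=O)CCCCCCc1cccnc1 | intermediate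
8 | (R)-2-methyl-9-(pyridin-3-yl)non-1-en-3-ol | C=C(C)[C@H](O)CCCCCCc1cccnc1 | intermediate
9 | bis(9-BBN) organoborane: C31-boryl, C15-O-borinate of the diol skeleton (pyridine–borane contact not drawn; not isolated) | C(B1C2CCCC1CCC2)[C@H](C)[C@H](OB1C2CCCC1CCC2)CCCCCCc1cccnc1 | intermediate
10 | (2S,3R)-2-methyl-9-(pyridin-3-yl)nonane-1,3-diol | OC[C@H](C)[C@H](O)CCCCCCc1cccnc1 | intermediate
11 | (2S,3R)-3-hydroxy-2-methyl-9-(pyridin-3-yl)nonyl 4-methylbenzenesulfonate | Cc1ccc(cc1)S(=O)(=O)OC[C@H](C)[C@H](O)CCCCCCc1cccnc1 | intermediate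
12 | (2R,3R)-1-iodo-2-methyl-9-(pyridin-3-yl)nonan-3-ol (not isolated) | IC[C@H](C)[C@H](O)CCCCCCc1cccnc1 | intermediate
13 | 1-[(2S,3R)-3-hydroxy-2-methyl-9-(pyridin-3-yl)nonyl]-3-(8-methyl-7-oxonon-8-en-1-yl)pyridin-1-ium iodide | C=C(C)C(=O)CCCCCCc1ccc[n+](c1)C[C@H](C)[C@H](O)CCCCCCc1cccnc1.[I-] | intermediate
14 | 24-membered keto bis(pyridinium) macrocycle diiodide; ring B N-arm CH2-CH(CH3)-CH(OH) (15R,32S), ring A N-arm CH2-CH(CH3)-C(=O), C2 epimers (not isolated) | O[C@H]1[C@@H](C)C[n+]2cccc(c2)CCCCCCC(=O)C(C)C[n+]2cccc(c2)CCCCCC1.[I-].[I-] | intermediate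
15 | dimethyl ketal of 14 at C25, diiodide | O[C@H]1[C@@H](C)C[n+]2cccc(c2)CCCCCCC(OC)(OC)C(C)C[n+]2cccc(c2)CCCCCC1.[I-].[I-] | intermediate
16 | macrocyclic bis(3-alkyl-1,2,5,6-tetrahydropyridine) ketal (C18=C27 and C8=C7; not isolated) | O[C@H]1[C@@H](C)CN2CCC=C(C2)CCCCCCC(OC)(OC)C(C)CN2CCC=C(C2)CCCCCC1 | intermediate
17 | macrocyclic bis(3-alkyl-1,4,5,6-tetrahydropyridine) ketal (enamines C17=C18 and C26=C8; not isolated) | O[C@H]1[C@@H](C)CN2CCCC(=C2)CCCCCCC(OC)(OC)C(C)CN2CCCC(=C2)CCCCCC1 | intermediate
18 | macrocyclic keto bis(2,3,4,5-tetrahydropyridinium) bis(trifluoroacetate) (iminium carbons C17 and C26; not isolated) | O[C@H]1[C@@H](C)C[N+]2=CC(CCC2)CCCCCCC(=O)C(C)C[N+]2=CC(CCC2)CCCCCC1.[O-]C(=O)C(F)(F)F.[O-]C(=O)C(F)(F)F | intermediate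
19 | CNP0236330.1; 2R,8S,15R,17S,18R,24R,26S,32S in the locants above | C[C@@H]1CN2CCC[C@@H]3CCCCCC[C@H]4O[C@H]5[C@H](CCCCC[C@@H](C1=O)[C@H]32)CCCN5C[C@@H]4C | target

**Count and risks**
Total step count: 8. Longest linear sequence: 8 steps (1 → 4 → 7 → 8 → 10 → 11 → 13 → 15 → 19; compound 7 enters a second time in step 6).

Most likely to fail:

Step 8. Hydride or base regiochemistry can leak to the C6-side enamine, which would close the bicycles at the wrong ring carbon. Enamines may be over-reduced if hydride survives into the acid stage. The configuration of the ring A set relative to the remote C15/C32 pair is settled only by thermodynamics across the macrocycle, so a diastereomer with the mirror-image ring A set may co-form; it would be returned to the pH 5 buffer at 60 °C to re-equilibrate.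

Fallback for step 8: setting out from 15, NaBH4 in MeOH is used alone and the bis(tetrahydropyridine) ketal 16 is isolated. mCPBA (2.0 equiv) in CH2Cl2 at 0 °C gives the bis(N-oxide) F1. TFAA at −10 °C (Polonovski–Potier reaction, regiospecific through the allylic C–H next to nitrogen) gives the conjugated bis(5,6-dihydropyridinium) salt F2. Aqueous acid, followed by K2CO3, then removes the ketal and lets the hydroxyl and the ketone enol add at C17 and C26, giving the doubly unsaturated bicyclic diene F3. H2 over 5% Rh on Al2O3 followed by the pH 5 equilibration returns to the route at 19.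

Step 7. The aza-Michael addition to an alpha-substituted enone may be too slow or too reversible at 2 mM, and the beta-pyridinium ketone can revert during ketalisation.

Fallback for step 7: setting out from 13, anhydrous HBr in CH2Cl2 at 0 °C adds across the enone to give the beta-bromo ketone hydrobromide F4. HC(OMe)3 in MeOH converts it into the bromo dimethyl ketal F5. NaHCO3 and NaI in MeCN (1 mM, 80 °C) then free the ring A pyridine and close the ring by an irreversible intramolecular Menshutkin reaction on the masked ketone, NaBr precipitating. The diiodide obtained is 15, where the route is rejoined.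

Step 6. Self-alkylation of 11 or of the iodide 12, and a second alkylation of the free pyridine of 13, compete with the wanted union.

Fallback for step 6: setting out from 11, mCPBA in CH2Cl2 at 0 °C masks its pyridine as the N-oxide tosylate F6, which can be stored. Heating F6 with NaI and 7 (1.5 equiv) in MeCN at 80 °C passes through the N-oxide iodide F7 and gives the linear pyridinium iodide N-oxide F8. Deoxygenation with B2pin2 in MeCN at 60 °C returns to the route at 13.

**Further compounds**
F1 | step 8 | bis(N-oxide) of 16 | O[C@H]1[C@@H](C)C[N+]2([O-])CCC=C(C2)CCCCCCC(OC)(OC)C(C)C[N+]2([O-])CCC=C(C2)CCCCCC1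
F2 | step 8 | macrocyclic bis(3-alkyl-5,6-dihydropyridinium) ketal bis(trifluoroacetate) | O[C@H]1[C@@H](C)C[N+]2=CC(=CCC2)CCCCCCC(OC)(OC)C(C)C[N+]2=CC(=CCC2)CCCCCC1.[O-]C(=O)C(F)(F)F.[O-]C(=O)C(F)(F)F
F3 | step 8 | 7,8:18,27-didehydro derivative of 19 (C2, C17, C24, C26 not yet fixed) | CC1CN2CCC=C3CCCCCC[C@H]4OC5C(CCCCCC(C1=O)C32)=CCCN5C[C@@H]4C
F4 | step 7 | HBr adduct of 13: 9-bromo-8-methyl-7-oxononyl arm on ring B, ring A pyridine as its hydrobromide (bromide iodide salt) | BrCC(C)C(=O)CCCCCCc1ccc[n+](c1)C[C@H](C)[C@H](O)CCCCCCc1ccc[nH+]c1.[Br-].[I-]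
F5 | step 7 | dimethyl ketal of F4 | BrCC(C)C(OC)(OC)CCCCCCc1ccc[n+](c1)C[C@H](C)[C@H](O)CCCCCCc1ccc[nH+]c1.[Br-].[I-]
F6 | step 6 | pyridine N-oxide of 11 | Cc1ccc(cc1)S(=O)(=O)OC[C@H](C)[C@H](O)CCCCCCc1ccc[n+]([O-])c1
F7 | step 6 | pyridine N-oxide of 12, (2R,3R)-1-iodo-2-methyl-9-(1-oxidopyridin-1-ium-3-yl)nonan-3-ol (formed in the flask) | IC[C@H](C)[C@H](O)CCCCCCc1ccc[n+]([O-])c1
F8 | step 6 | ring A pyridine N-oxide of 13 (iodide salt) | C=C(C)C(=O)CCCCCCc1ccc[n+](c1)C[C@H](C)[C@H](O)CCCCCCc1ccc[n+]([O-])c1.[I-]
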